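The C4–C4a bond of ring A, where sp3 C4 meets the tetrasubstituted C4a=C8a alkene, is the disconnection on which the route rests. The precursor is a 6,6-dimethylcyclohexenyl triflate carrying at C8a an open-chain 2-(silylmethylidene)but-3-enyl arm, whose C2=CH–Si geometry comes from anti-carbomagnesiation of propargyl alcohol. In one operation, hydroboration of the vinyl group and palladium-catalysed alkyl–alkenyl coupling close ring A and leave the Z-alkenylsilane untouched. Iododesilylation and a second B-alkyl coupling with an enantiopure 6-vinyl-1,2-dioxane ester (tertiary C–O by Sharpless epoxide perhydrolysis, secondary C–O by hydroperoxide displacement of a crotylation-derived mesylate), then saponification, finish the synthesis.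

Key step: step 6

Remark on the chemistry: the target is read as (2S)-2-[(3R,6S)-…]propanoic acid with a Z exocyclic alkene (side chain cis to C1; naphthalene numbering with the exocyclic alkene at C2 and the gem-dimethyl group at C5), and ketone 11 is carried as the racemate because its only stereocentre is erased in step 5.

Step 1
Reactants: 1 prop-2-yn-1-ol (propargyl alcohol); 2 vinylmagnesium bromide
Product: 4 (2Z)-2-(iodomethylidene)but-3-en-1-ol, via bromomagnesium alkenylmagnesium alkoxide 3 (not isolated)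
Conditions: 2 (2.5 equiv), CuI (10 mol%), THF, 0 °C → rt; then I2, –78 → 0 °C; aq. NH4Cl/Na2S2O3
Reagents that add atoms: iodine, II
Why: Copper-catalysed anti-carbomagnesiation of the propargylic alkoxide delivers the vinyl group to the internal alkyne carbon and magnesium to the terminal carbon cis to the CH2O arm (held as a five-membered chelate), and iodinolysis of the C–Mg bond with retention fixes the Z geometry; no stereocentre is formed.

Step 2
Reactants: 4 (2Z)-2-(iodomethylidene)but-3-en-1-ol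
Product: 7 (2Z)-2-[(trimethylsilyl)methylidene]but-3-en-1-ol, via dilithio species 5 (not isolated), via bis-silylated ether 6 (not isolated)
Conditions: t-BuLi (3.1 equiv), Et2O, –78 °C; Me3SiCl (2.5 equiv), –78 °C → rt; then K2CO3 (cat.), MeOH, 0 °C
Reagents that add atoms: chlorotrimethylsilane, C[Si](C)(C)Cl
Why: Iodine–lithium exchange on the lithium alkoxide gives a configurationally stable alkenyllithium that is silylated with retention (halogen–metal exchange, then electrophilic trapping), and the O–Si bond formed alongside is cleaved by mild methanolysis that leaves the C–Si bond alone.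

Step 3
Reactants: 7 (2Z)-2-[(trimethylsilyl)methylidene]but-3-en-1-ol
Product: 8 [(1Z)-2-(bromomethyl)buta-1,3-dien-1-yl]trimethylsilane
Conditions: CBr4, PPh3, CH2Cl2, 0 °C
Reagents that add atoms: tetrabromomethane, BrC(Br)(Br)Br
Why: Appel bromination converts the primary allylic alcohol into the bromide by SN2 displacement at CH2, which cannot touch the alkene geometry.

Step 4
Reactants: 9 2,2-dimethylcyclohexan-1-one; 8 [(1Z)-2-(bromomethyl)buta-1,3-dien-1-yl]trimethylsilane
Product: 11 (±)-2,2-dimethyl-6-{(2E)-2-[(trimethylsilyl)methylidene]but-3-en-1-yl}cyclohexan-1-one, via lithium enolate 10 (not isolated)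
Conditions: LiN(iPr)2 (1.05 equiv), THF, –78 °C; then 8, DMPU, –78 → 0 °C
Reagents that add atoms: none
Why: Kinetic lithium enolate alkylation: 9 can enolise only toward C6 because C2 is quaternary, the primary allylic bromide reacts by direct SN2, and the new stereocentre forms as a racemate that is erased in step 5.

Step 5
Reactants: 11 (±)-2,2-dimethyl-6-{(2E)-2-[(trimethylsilyl)methylidene]but-3-en-1-yl}cyclohexan-1-one
Product: 13 6,6-dimethyl-2-{(2E)-2-[(trimethylsilyl)methylidene]but-3-en-1-yl}cyclohex-1-en-1-yl trifluoromethanesulfonate, via tetrasubstituted lithium enolate 12 (not isolated)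
Conditions: LiN(iPr)2 (1.2 equiv), THF, –78 → 0 °C; PhNTf2, 0 °C → rt; aq. NH4Cl
Reagents that add atoms: N-phenylbis(trifluoromethanesulfonimide), O=S(=O)(N(c1ccccc1)S(=O)(=O)C(F)(F)F)C(F)(F)F
Why: Enolate O-sulfonylation: the only remaining α-hydrogen sits on the alkylated carbon, so the tetrasubstituted enolate and with it the position of the enol triflate are fixed without a regiochemical choice.

Step 6
Reactants: 13 6,6-dimethyl-2-{(2E)-2-[(trimethylsilyl)methylidene]but-3-en-1-yl}cyclohex-1-en-1-yl trifluoromethanesulfonate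
Product: 15 (Z)-[(5,5-dimethyl-3,4,5,6,7,8-hexahydronaphthalen-2(1H)-ylidene)methyl]trimethylsilane, via B-alkyl-9-BBN adduct 14 (not isolated)
Conditions: 9-BBN dimer (0.55 equiv), THF, 0 °C → rt; then PdCl2(dppf) (5 mol%), aq. K3PO4 (3 equiv), THF/DMF, 60 °C, degassed
Reagents that add atoms: none
Why: 9-BBN adds its B–H bond across the monosubstituted C3=C4 vinyl group with boron at terminal C4 to give homoallylic borane 14; zerovalent palladium then inserts into the C4a–OTf bond, the phosphate-activated alkyl group passes from boron to palladium within the same molecule, and reductive elimination joins C4 to C4a. The closest known reaction type is the intramolecular B-alkyl Suzuki–Miyaura coupling of hydroborated alkenyl-tethered enol triflates. Ring A closes as a six-membered carbocycle through a seven-membered palladacycle, in endo mode with respect to the triflate alkene, so C4a and C8a both lie in the new ring and the double bond stays tetrasubstituted at C4a=C8a. No stereocentre is created; the one stereochemical element at stake, the C2=CH–Si geometry (silicon cis to C1), was set by the anti-carbomagnesiation of step 1 and is only carried through. The step needs chemoselective hydroboration of the vinyl group, which the bulk of 9-BBN secures against the silicon-shielded trisubstituted alkene and the tetrasubstituted enol triflate, and it needs an unscrambled alkenylsilane, which holds because neither boron nor palladium ever sits on that alkene. Reductive elimination must also beat β-hydride loss, which the wide-bite-angle dppf ligand and the intramolecular setting favour.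

Step 7
Reactants: 15 (Z)-[(5,5-dimethyl-3,4,5,6,7,8-hexahydronaphthalen-2(1H)-ylidene)methyl]trimethylsilane
Product: 16 (2Z)-2-(iodomethylidene)-5,5-dimethyl-1,2,3,4,5,6,7,8-octahydronaphthalene
Conditions: N-iodosuccinimide (1.1 equiv), 2,6-lutidine, (CF3)2CHOH, 0 °C, dark; aq. Na2S2O3
Reagents that add atoms: N-iodosuccinimide, O=C1CCC(=O)N1I
Why: Ipso-iododesilylation: electrophilic iodine attacks the silicon-bearing carbon and the β-silyl cation turns by the shortest path before silicon is lost, so the iodide inherits the geometry of the silane (retention), while iodonium formation at the C4a=C8a alkene is reversible in the poorly nucleophilic solvent and has no outlet.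

Step 8
Reactants: 17 geranyl acetate [(2E)-3,7-dimethylocta-2,6-dien-1-yl acetate]
Product: 19 (2E)-3-methyl-6-oxohex-2-en-1-yl acetate, via ozonide 18 (not isolated)
Conditions: O3 (1.0 equiv), CH2Cl2, –78 °C; then Me2S, –78 °C → rt
Reagents that add atoms: ozone, [O-][O+]=O
Why: Chemoselective ozonolysis with one equivalent of ozone cleaves the electron-richer 6,7-alkene in preference to the 2,3-alkene deactivated by the allylic acetate, and dimethyl sulfide reduces the ozonide to the aldehyde.

Step 9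
Reactants: 19 (2E)-3-methyl-6-oxohex-2-en-1-yl acetate
Product: 21 (2E,6S,7R)-6-hydroxy-3,7-dimethylnona-2,8-dien-1-yl acetate, via borinate ester 20 (not isolated)
Conditions: trans-2-butene, n-BuLi, KOtBu, THF, –78 → –45 °C; (+)-Ipc2BOMe, –78 °C; BF3·OEt2; then 19, –78 °C; ethanolamine, rt
Reagents that add atoms: (E)-crotyldiisopinocampheylborane of the (–)-α-pinene series, C/C=C/CB([C@H]1C[C@H]2C[C@@H]([C@@H]1C)C2(C)C)[C@H]1C[C@H]2C[C@@H]([C@@H]1C)C2(C)C
Why: Brown crotylboration through a closed chair (Zimmerman–Traxler) transition state: the E geometry of the crotyl unit sets the 6,7-anti relationship and the isopinocampheyl groups of the (–)-α-pinene series direct addition to the Re face of the aldehyde, giving the (6S,7R) alcohol, while the non-oxidative ethanolamine work-up spares the allylic acetate.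

Step 10
Reactants: 21 (2E,6S,7R)-6-hydroxy-3,7-dimethylnona-2,8-dien-1-yl acetate
Product: 22 (2E,6S,7R)-6-(methanesulfonyloxy)-3,7-dimethylnona-2,8-dien-1-yl acetate
Conditions: MsCl, Et3N, CH2Cl2, 0 °C
Reagents that add atoms: methanesulfonyl chloride, CS(=O)(=O)Cl
Why: Sulfonylation of the secondary alcohol forms only an O–S bond, so C6 keeps its configuration and gains the leaving group for the later peroxide ring closure.

Step 11
Reactants: 22 (2E,6S,7R)-6-(methanesulfonyloxy)-3,7-dimethylnona-2,8-dien-1-yl acetate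
Product: 23 (2E,6S,7R)-1-hydroxy-3,7-dimethylnona-2,8-dien-6-yl methanesulfonate
Conditions: K2CO3 (0.2 equiv), MeOH, 0 °C
Reagents that add atoms: none
Why: Carbonate-catalysed transesterification removes the primary allylic acetate at 0 °C, conditions under which the secondary mesylate neither substitutes nor eliminates.

Step 12
Reactants: 23 (2E,6S,7R)-1-hydroxy-3,7-dimethylnona-2,8-dien-6-yl methanesulfonate
Product: 24 (3S,4R)-1-[(2S,3S)-3-(hydroxymethyl)-2-methyloxiran-2-yl]-4-methylhex-5-en-3-yl methanesulfonate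
Conditions: Ti(OiPr)4 (10 mol%), L-(+)-diethyl tartrate (12 mol%), t-BuOOH, 4 Å molecular sieves, CH2Cl2, –20 °C
Reagents that add atoms: tert-butyl hydroperoxide, CC(C)(C)OO
Why: Sharpless asymmetric epoxidation: the titanium tartrate complex epoxidises only the allylic alcohol alkene, and L-(+)-diethyl tartrate delivers oxygen to the face that gives the (2S,3S)-epoxide, leaving the terminal vinyl group and the mesylate untouched.

Step 13
Reactants: 24 (3S,4R)-1-[(2S,3S)-3-(hydroxymethyl)-2-methyloxiran-2-yl]-4-methylhex-5-en-3-yl methanesulfonate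
Product: 26 (1S)-1-[(3R,6R)-6-[(2R)-but-3-en-2-yl]-3-methyl-1,2-dioxan-3-yl]ethane-1,2-diol, via tertiary hydroperoxide 25 (not isolated)
Conditions: H2O2 (anhydrous, in Et2O, excess), H3PMo12O40 (2 mol%), Et2O, rt; then crude, Cs2CO3, DMF, 0 °C → rt
Reagents that add atoms: hydrogen peroxide, OO
Why: Acid-catalysed epoxide perhydrolysis followed by intramolecular hydroperoxide alkylation: H2O2 opens the epoxide at the tertiary carbon with inversion (3S to 3R), and the cesium hydroperoxide then displaces the mesylate in a 6-exo-tet SN2 closure with inversion at the secondary carbon, so both ring stereocentres derive from the reagent-controlled steps 9 and 12.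

Step 14
Reactants: 26 (1S)-1-[(3R,6R)-6-[(2R)-but-3-en-2-yl]-3-methyl-1,2-dioxan-3-yl]ethane-1,2-diol
Product: 29 (2S)-2-[(3R,6R)-6-[(1S)-1,2-dihydroxyethyl]-6-methyl-1,2-dioxan-3-yl]propanoic acid, via ozonide 27 (not isolated), via aldehyde 28 (not isolated)
Conditions: O3, CH2Cl2, –78 °C; Me2S, –78 °C → rt; then crude, NaClO2, NaH2PO4, 2-methyl-2-butene, t-BuOH/H2O, 0 °C
Reagents that add atoms: ozone, [O-][O+]=O; sodium chlorite, [Na+].[O-]Cl=O
Why: Ozonolysis of the only alkene and Pinnick oxidation of the crude aldehyde: the dialkyl peroxide is inert to ozone, dimethyl sulfide and chlorite, and the weakly acidic buffer keeps the α-stereocentre from epimerising and the β-peroxy aldehyde from eliminating.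

Step 15
Reactants: 29 (2S)-2-[(3R,6R)-6-[(1S)-1,2-dihydroxyethyl]-6-methyl-1,2-dioxan-3-yl]propanoic acid
Product: 30 methyl (2S)-2-[(3R,6R)-6-[(1S)-1,2-dihydroxyethyl]-6-methyl-1,2-dioxan-3-yl]propanoate
Conditions: Me3SiCHN2, toluene/MeOH, 0 °C
Reagents that add atoms: (trimethylsilyl)diazomethane, C[Si](C)(C)C=[N+]=[N-]
Why: Carboxylic acid O-methylation by the diazoalkane runs under neutral conditions, so neither the peroxide nor the α-stereocentre is at risk.

Step 16
Reactants: 30 methyl (2S)-2-[(3R,6R)-6-[(1S)-1,2-dihydroxyethyl]-6-methyl-1,2-dioxan-3-yl]propanoate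
Product: 31 methyl (2S)-2-[(3R,6R)-6-formyl-6-methyl-1,2-dioxan-3-yl]propanoate
Conditions: NaIO4, THF/pH 7 buffer, 0 °C
Reagents that add atoms: none
Why: Malaprade glycol cleavage by periodate gives an aldehyde on a quaternary carbon, which can neither epimerise nor trigger base-induced peroxide fragmentation from that position.

Step 17
Reactants: 31 methyl (2S)-2-[(3R,6R)-6-formyl-6-methyl-1,2-dioxan-3-yl]propanoate
Product: 32 methyl (2S)-2-[(3R,6R)-6-ethenyl-6-methyl-1,2-dioxan-3-yl]propanoate
Conditions: Ph3PCH3Br, KN(SiMe3)2, THF, –78 → 0 °C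
Reagents that add atoms: methyltriphenylphosphonium bromide, C[P+](c1ccccc1)(c1ccccc1)c1ccccc1.[Br-]
Why: Wittig methylenation: the small ylide adds to the non-enolisable aldehyde at low temperature much faster than it can attack the ester or the dialkyl peroxide.

Step 18
Reactants: 32 methyl (2S)-2-[(3R,6R)-6-ethenyl-6-methyl-1,2-dioxan-3-yl]propanoate; 16 (2Z)-2-(iodomethylidene)-5,5-dimethyl-1,2,3,4,5,6,7,8-octahydronaphthalene
Product: 34 methyl (2S)-2-[(3R,6S)-6-{(3Z)-3-[5,5-dimethyl-3,4,5,6,7,8-hexahydronaphthalen-2(1H)-ylidene]propyl}-6-methyl-1,2-dioxan-3-yl]propanoate, via B-alkyl-9-BBN adduct 33 (not isolated)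
Conditions: 9-BBN dimer (0.6 equiv), THF, 0 °C → rt; then 16 (1.2 equiv), PdCl2(dppf) (10 mol%), AsPh3, aq. Cs2CO3, DMF/THF, rt, dark
Reagents that add atoms: none
Why: B-alkyl Suzuki–Miyaura coupling: 9-BBN adds to the terminal carbon of the vinyl group, and transfer of the primary alkyl group to the alkenylpalladium iodide followed by reductive elimination retains the Z geometry at room temperature, mild enough for the ester and the dialkyl peroxide; no stereocentre is touched.

Step 19
Reactants: 34 methyl (2S)-2-[(3R,6S)-6-{(3Z)-3-[5,5-dimethyl-3,4,5,6,7,8-hexahydronaphthalen-2(1H)-ylidene]propyl}-6-methyl-1,2-dioxan-3-yl]propanoate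
Product: 35 (2S)-2-[(3R,6S)-6-{(3Z)-3-[5,5-dimethyl-3,4,5,6,7,8-hexahydronaphthalen-2(1H)-ylidene]propyl}-6-methyl-1,2-dioxan-3-yl]propanoic acid
Conditions: LiOH, THF/MeOH/H2O, 0 °C → rt; then dilute HCl to pH 3–4
Reagents that add atoms: lithium hydroxide, [Li+].[OH-]
Why: Saponification by acyl–oxygen cleavage with hydroxide at low temperature, the usual way of freeing 1,2-dioxane acids of this kind, should leave the α-stereocentre and the O–O bond intact.

Compound list
1 | prop-2-yn-1-ol (propargyl alcohol) | C#CCO | starting material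
2 | vinylmagnesium bromide | C=C[Mg]Br | starting material
3 | bromomagnesium (2Z)-2-[(bromomagnesio)methylidene]but-3-en-1-olate | Br[Mg]OC/C(C=C)=C\[Mg]Br | intermediate
4 | (2Z)-2-(iodomethylidene)but-3-en-1-ol | OC/C(C=C)=C\I | intermediate
5 | lithium (2Z)-2-(lithiomethylidene)but-3-en-1-olate | [Li]OC/C(C=C)=C\[Li] | intermediate
6 | trimethyl{[(2Z)-2-[(trimethylsilyl)methylidene]but-3-en-1-yl]oxy}silane | C[Si](C)(C)OC/C(C=C)=C\[Si](C)(C)C | intermediate
7 | (2Z)-2-[(trimethylsilyl)methylidene]but-3-en-1-ol | OC/C(C=C)=C\[Si](C)(C)C | intermediate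
8 | [(1Z)-2-(bromomethyl)buta-1,3-dien-1-yl]trimethylsilane | BrC/C(C=C)=C\[Si](C)(C)C | intermediate
9 | 2,2-dimethylcyclohexan-1-one | CC1(C)CCCCC1=O | starting material
10 | lithium 6,6-dimethylcyclohex-1-en-1-olate | [Li]OC1=CCCCC1(C)C | intermediate
11 | (±)-2,2-dimethyl-6-{(2E)-2-[(trimethylsilyl)methylidene]but-3-en-1-yl}cyclohexan-1-one | C=C/C(=C/[Si](C)(C)C)CC1CCCC(C)(C)C1=O | intermediate
12 | lithium 6,6-dimethyl-2-{(2E)-2-[(trimethylsilyl)methylidene]but-3-en-1-yl}cyclohex-1-en-1-olate | C=C/C(=C/[Si](C)(C)C)CC1=C(O[Li])C(C)(C)CCC1 | intermediate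
13 | 6,6-dimethyl-2-{(2E)-2-[(trimethylsilyl)methylidene]but-3-en-1-yl}cyclohex-1-en-1-yl trifluoromethanesulfonate | C=C/C(=C/[Si](C)(C)C)CC1=C(OS(=O)(=O)C(F)(F)F)C(C)(C)CCC1 | intermediate
14 | 2-{(2Z)-4-(9-borabicyclo[3.3.1]nonan-9-yl)-2-[(trimethylsilyl)methylidene]butyl}-6,6-dimethylcyclohex-1-en-1-yl trifluoromethanesulfonate (silicon cis to the ring-bearing CH2) | C[Si](C)(C)/C=C(/CCB1C2CCCC1CCC2)CC1=C(OS(=O)(=O)C(F)(F)F)C(C)(C)CCC1 | intermediate
15 | (Z)-[(5,5-dimethyl-3,4,5,6,7,8-hexahydronaphthalen-2(1H)-ylidene)methyl]trimethylsilane | C[Si](C)(C)/C=C1/CCC2=C(CCCC2(C)C)C1 | intermediate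
16 | (2Z)-2-(iodomethylidene)-5,5-dimethyl-1,2,3,4,5,6,7,8-octahydronaphthalene | I/C=C1/CCC2=C(CCCC2(C)C)C1 | intermediate
17 | geranyl acetate, (2E)-3,7-dimethylocta-2,6-dien-1-yl acetate | CC(C)=CCC/C(C)=C/COC(C)=O | starting material
18 | (2E)-5-(5,5-dimethyl-1,2,4-trioxolan-3-yl)-3-methylpent-2-en-1-yl acetate (ozonide, mixture at the trioxolane carbon) | CC(=O)OC/C=C(\C)CCC1OOC(C)(C)O1 | intermediate
19 | (2E)-3-methyl-6-oxohex-2-en-1-yl acetate | CC(=O)OC/C=C(\C)CCC=O | intermediate
20 | (2E,6S,7R)-6-{[bis(isopinocampheyl)boranyl]oxy}-3,7-dimethylnona-2,8-dien-1-yl acetate | CC(=O)OC/C=C(\C)CC[C@H](OB([C@H]1C[C@H]2C[C@@H]([C@@H]1C)C2(C)C)[C@H]1C[C@H]2C[C@@H]([C@@H]1C)C2(C)C)[C@H](C)C=C | intermediate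
21 | (2E,6S,7R)-6-hydroxy-3,7-dimethylnona-2,8-dien-1-yl acetate | CC(=O)OC/C=C(\C)CC[C@H](O)[C@H](C)C=C | intermediate
22 | (2E,6S,7R)-6-(methanesulfonyloxy)-3,7-dimethylnona-2,8-dien-1-yl acetate | CC(=O)OC/C=C(\C)CC[C@H](OS(C)(=O)=O)[C@H](C)C=C | intermediate
23 | (2E,6S,7R)-1-hydroxy-3,7-dimethylnona-2,8-dien-6-yl methanesulfonate | OC/C=C(\C)CC[C@H](OS(C)(=O)=O)[C@H](C)C=C | intermediate
24 | (3S,4R)-1-[(2S,3S)-3-(hydroxymethyl)-2-methyloxiran-2-yl]-4-methylhex-5-en-3-yl methanesulfonate | OC[C@@H]1O[C@@]1(C)CC[C@H](OS(C)(=O)=O)[C@H](C)C=C | intermediate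
25 | (2S,3R,6S,7R)-3-hydroperoxy-1,2-dihydroxy-3,7-dimethylnon-8-en-6-yl methanesulfonate | OC[C@H](O)[C@](C)(OO)CC[C@H](OS(C)(=O)=O)[C@H](C)C=C | intermediate
26 | (1S)-1-[(3R,6R)-6-[(2R)-but-3-en-2-yl]-3-methyl-1,2-dioxan-3-yl]ethane-1,2-diol | OC[C@H](O)[C@@]1(C)CC[C@H]([C@H](C)C=C)OO1 | intermediate
27 | (1S)-1-[(3R,6R)-3-methyl-6-[(1S)-1-(1,2,4-trioxolan-3-yl)ethyl]-1,2-dioxan-3-yl]ethane-1,2-diol (ozonide, mixture at the trioxolane carbon) | OC[C@H](O)[C@@]1(C)CC[C@H]([C@H](C)C2OCOO2)OO1 | intermediate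
28 | (2S)-2-[(3R,6R)-6-[(1S)-1,2-dihydroxyethyl]-6-methyl-1,2-dioxan-3-yl]propanal | OC[C@H](O)[C@@]1(C)CC[C@H]([C@H](C)C=O)OO1 | intermediate
29 | (2S)-2-[(3R,6R)-6-[(1S)-1,2-dihydroxyethyl]-6-methyl-1,2-dioxan-3-yl]propanoic acid | OC[C@H](O)[C@@]1(C)CC[C@H]([C@H](C)C(=O)O)OO1 | intermediate
30 | methyl (2S)-2-[(3R,6R)-6-[(1S)-1,2-dihydroxyethyl]-6-methyl-1,2-dioxan-3-yl]propanoate | OC[C@H](O)[C@@]1(C)CC[C@H]([C@H](C)C(=O)OC)OO1 | intermediate
31 | methyl (2S)-2-[(3R,6R)-6-formyl-6-methyl-1,2-dioxan-3-yl]propanoate | O=C[C@@]1(C)CC[C@H]([C@H](C)C(=O)OC)OO1 | intermediate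
32 | methyl (2S)-2-[(3R,6R)-6-ethenyl-6-methyl-1,2-dioxan-3-yl]propanoate | C=C[C@@]1(C)CC[C@H]([C@H](C)C(=O)OC)OO1 | intermediate
33 | methyl (2S)-2-[(3R,6S)-6-[2-(9-borabicyclo[3.3.1]nonan-9-yl)ethyl]-6-methyl-1,2-dioxan-3-yl]propanoate | C[C@H](C(=O)OC)[C@H]1CC[C@](C)(CCB2C3CCCC2CCC3)OO1 | intermediate
34 | methyl (2S)-2-[(3R,6S)-6-{(3Z)-3-[5,5-dimethyl-3,4,5,6,7,8-hexahydronaphthalen-2(1H)-ylidene]propyl}-6-methyl-1,2-dioxan-3-yl]propanoate | C[C@H](C(=O)OC)[C@H]1CC[C@](C)(CC/C=C2/CCC3=C(CCCC3(C)C)C2)OO1 | intermediate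
35 | (2S)-2-[(3R,6S)-6-{(3Z)-3-[5,5-dimethyl-3,4,5,6,7,8-hexahydronaphthalen-2(1H)-ylidene]propyl}-6-methyl-1,2-dioxan-3-yl]propanoic acid | C[C@H](C(=O)O)[C@H]1CC[C@](C)(CC/C=C2/CCC3=C(CCCC3(C)C)C2)OO1 | target

Total step count: 19. Longest linear sequence: 12 steps (17 to 35, steps 8 to 19); the bicyclic arm (steps 1 to 7) joins at step 18.

Steps most likely to fail

Step 6. Oxidative addition into the hindered tetrasubstituted triflate next to the quaternary carbon may be slow, so that protodeboronation or β-hydride loss from the alkylpalladium intermediate outruns ring closure. The fallback sets out from 13. Adduct 14 is oxidised with NaBO3 to the primary alcohol 2-{(2E)-4-hydroxy-2-[(trimethylsilyl)methylidene]butyl}-6,6-dimethylcyclohex-1-en-1-yl trifluoromethanesulfonate F1. Appel iodination (I2, PPh3, imidazole) gives the primary iodide F2, and insertion of Zn (LiCl, THF) gives the alkylzinc iodide F3. An intramolecular Negishi coupling (Pd(PPh3)4, THF, 50 °C), in which transmetalation needs no base, then closes ring A and the route comes back at 15.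

Step 7. Electrophilic iodine may be drawn to the electron-rich C4a=C8a alkene, or the β-silyl cation may live long enough for the geometry to leak. The fallback sets out from 4 and swaps silicon for germanium. The dilithio species 5 is quenched with one equivalent of Et3GeCl to give (2Z)-2-[(triethylgermyl)methylidene]but-3-en-1-ol F4. Steps 3 to 6, applied unchanged, lead through the bromide F5, the racemic ketone F6 (from enolate 10), its lithium enolate F7, the enol triflate F8 and the B-alkyl-9-BBN adduct F9 to the bicyclic alkenylgermane F10. The C–Ge bond is inert in the palladium step yet far more prone to ipso-substitution than C–Si, so N-iodosuccinimide in MeCN at –20 °C should cleave it with retention, and the route comes back at 16.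

Step 18. The O–O bond may be reduced by the B–H reagent or the alkylborane, or the β-peroxy ester may ring-open under the aqueous base of the coupling. The fallback sets out from aldehyde 31 and avoids boron. Ohira–Bestmann homologation (dimethyl (1-diazo-2-oxopropyl)phosphonate, K2CO3, MeOH, 0 °C) gives the alkyne methyl (2S)-2-[(3R,6R)-6-ethynyl-6-methyl-1,2-dioxan-3-yl]propanoate F11. Sonogashira coupling with 16 (PdCl2(PPh3)2, CuI, Et3N, rt) gives the enyne F12 with the alkene geometry retained. Diimide (2-nitrobenzenesulfonyl hydrazide, Et3N), a reductant that spares O–O bonds, should saturate the alkyne by way of the disubstituted alkene while leaving the trisubstituted and tetrasubstituted alkenes, and the route comes back at 34.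

Further compounds
F1 | step 6 | 2-{(2E)-4-hydroxy-2-[(trimethylsilyl)methylidene]butyl}-6,6-dimethylcyclohex-1-en-1-yl trifluoromethanesulfonate | C[Si](C)(C)/C=C(/CCO)CC1=C(OS(=O)(=O)C(F)(F)F)C(C)(C)CCC1
F2 | step 6 | 2-{(2E)-4-iodo-2-[(trimethylsilyl)methylidene]butyl}-6,6-dimethylcyclohex-1-en-1-yl trifluoromethanesulfonate | C[Si](C)(C)/C=C(/CCI)CC1=C(OS(=O)(=O)C(F)(F)F)C(C)(C)CCC1
F3 | step 6 | iodo{(3E)-3-[(3,3-dimethyl-2-{[(trifluoromethyl)sulfonyl]oxy}cyclohex-1-en-1-yl)methyl]-4-(trimethylsilyl)but-3-en-1-yl}zinc | C[Si](C)(C)/C=C(/CC[Zn]I)CC1=C(OS(=O)(=O)C(F)(F)F)C(C)(C)CCC1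
F4 | step 7 | (2Z)-2-[(triethylgermyl)methylidene]but-3-en-1-ol | OC/C(C=C)=C\[Ge](CC)(CC)CC
F5 | step 7 | [(1Z)-2-(bromomethyl)buta-1,3-dien-1-yl]triethylgermane | BrC/C(C=C)=C\[Ge](CC)(CC)CC
F6 | step 7 | (±)-2,2-dimethyl-6-{(2E)-2-[(triethylgermyl)methylidene]but-3-en-1-yl}cyclohexan-1-one | C=C/C(=C/[Ge](CC)(CC)CC)CC1CCCC(C)(C)C1=O
F7 | step 7 | lithium 6,6-dimethyl-2-{(2E)-2-[(triethylgermyl)methylidene]but-3-en-1-yl}cyclohex-1-en-1-olate | C=C/C(=C/[Ge](CC)(CC)CC)CC1=C(O[Li])C(C)(C)CCC1
F8 | step 7 | 6,6-dimethyl-2-{(2E)-2-[(triethylgermyl)methylidene]but-3-en-1-yl}cyclohex-1-en-1-yl trifluoromethanesulfonate | C=C/C(=C/[Ge](CC)(CC)CC)CC1=C(OS(=O)(=O)C(F)(F)F)C(C)(C)CCC1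
F9 | step 7 | 2-{(2Z)-4-(9-borabicyclo[3.3.1]nonan-9-yl)-2-[(triethylgermyl)methylidene]butyl}-6,6-dimethylcyclohex-1-en-1-yl trifluoromethanesulfonate | CC[Ge](CC)(CC)/C=C(/CCB1C2CCCC1CCC2)CC1=C(OS(=O)(=O)C(F)(F)F)C(C)(C)CCC1
F10 | step 7 | (Z)-[(5,5-dimethyl-3,4,5,6,7,8-hexahydronaphthalen-2(1H)-ylidene)methyl]triethylgermane | CC[Ge](CC)(CC)/C=C1/CCC2=C(CCCC2(C)C)C1
F11 | step 18 | methyl (2S)-2-[(3R,6R)-6-ethynyl-6-methyl-1,2-dioxan-3-yl]propanoate | C#C[C@@]1(C)CC[C@H]([C@H](C)C(=O)OC)OO1
F12 | step 18 | methyl (2S)-2-[(3R,6R)-6-{(3Z)-3-[5,5-dimethyl-3,4,5,6,7,8-hexahydronaphthalen-2(1H)-ylidene]prop-1-yn-1-yl}-6-methyl-1,2-dioxan-3-yl]propanoate | C[C@H](C(=O)OC)[C@H]1CC[C@](C)(C#C/C=C2/CCC3=C(CCCC3(C)C)C2)OO1
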